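**Retrosynthetic overview**

1. The target is a 5-methoxy-7-hydroxyisoflavone with an (S)-2-hydroxy-3-methylbutyl chain on C6 and a prenyl group on C8. The plan rests on one feature: the pyranone oxygen O1 of ring C sits on C8a of ring A, the carbon ortho to C4a, which carries the C4 carbonyl. O1 can therefore arrive as the enol oxygen of a C2 formyl group and be joined to a C8a bromide, so ring A needs only its two phenolic oxygens, O5 and O7.
2. Disconnections, in retrosynthetic order: O1–C8a (copper-mediated intramolecular O-arylation), C2–C3 (formylation of a bromo deoxybenzoin), C4–C4a (aryl Grignard reagent plus arylacetic Weinreb amide), C6–CH2 (aryl Grignard opening of (R)-isopropyloxirane made from L-valine).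
3. After ring closure: acid unmasking, O7 propargylation and O5 methylation (told apart by the 5-OH···O=C4 hydrogen bond), Lindlar reduction, aromatic Claisen rearrangement to C8, deallylation.
4. Ring order: rings A and B are bought as benzenes (5-bromoresorcinol, 4-hydroxyphenylacetic acid); ring C is the only ring formed, in step 13.

Key step: step 13

Remark on the chemistry: O5 is carried through the ring closure as a MOM ether and methylated only in the chromone, and O4' is carried as an allyl ether. In the open-chain bromo ketone the carbonyl is twisted between Br and OMOM and cannot direct a selective MOM/methyl exchange, whereas the peri hydrogen bond of the chromone separates O5 from O7 reliably; the allyl ether keeps O4' out of the O7 alkylation. Chromone numbering is used for ring positions throughout.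

**Route**

Step 1
Reactants: 1 L-valine
Product: 2 (2S)-2-chloro-3-methylbutanoic acid
Conditions: NaNO2, 6 M HCl, 0 °C → rt
Reagents that add atoms: hydrochloric acid, Cl
Why: Diazotisation of the α-amino acid with chloride capture runs through the α-lactone (double inversion), so the (S) centre of L-valine is carried over with net retention.

Step 2
Reactants: 2 (2S)-2-chloro-3-methylbutanoic acid
Product: 3 (2S)-2-chloro-3-methylbutan-1-ol
Conditions: LiAlH4, Et2O, 0 °C; aqueous work-up
Reagents that add atoms: none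
Why: Hydride reduction of the carboxylic acid at low temperature should leave the hindered secondary C–Cl bond and its configuration untouched.

Step 3
Reactants: 3 (2S)-2-chloro-3-methylbutan-1-ol
Product: 4 (2R)-2-(propan-2-yl)oxirane
Conditions: KOH, H2O, 0 → 40 °C, product distilled out
Reagents that add atoms: none
Why: Intramolecular Williamson etherification (SN2 of the alkoxide on C2) inverts the chlorine-bearing carbon and should give the (R)-epoxide.

Step 4
Reactants: 5 4-hydroxyphenylacetic acid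
Product: 6 2-(4-hydroxyphenyl)-N-methoxy-N-methylacetamide
Conditions: MeNHOMe·HCl, EDC·HCl, HOBt, iPr2NEt, CH2Cl2, 0 °C → rt
Reagents that add atoms: N,O-dimethylhydroxylamine hydrochloride, CNOC.Cl
Why: Carbodiimide amide coupling through the HOBt active ester acylates the amine much faster than the free phenol.

Step 5
Reactants: 6 2-(4-hydroxyphenyl)-N-methoxy-N-methylacetamide
Product: 7 N-methoxy-N-methyl-2-[4-(prop-2-enyloxy)phenyl]acetamide
Conditions: allyl bromide, K2CO3, acetone, reflux
Reagents that add atoms: allyl bromide, C=CCBr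
Why: Williamson etherification of the phenoxide; the amide α-protons are not acidic enough for K2CO3.

Step 6
Reactants: 8 5-bromoresorcinol
Product: 9 1-bromo-3,5-bis(methoxymethoxy)benzene
Conditions: MOMCl, iPr2NEt, CH2Cl2, 0 °C → rt
Reagents that add atoms: chloromethyl methyl ether, COCCl
Why: O-alkylation of both phenols with the α-chloro ether gives the bis-acetal that directs the next metalation.

Step 7
Reactants: 9 1-bromo-3,5-bis(methoxymethoxy)benzene
Product: 11 5-bromo-2-iodo-1,3-bis(methoxymethoxy)benzene, via aryllithium 10 (not isolated)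
Conditions: LiN(iPr)2 (commercial solution), THF, −78 °C; I2, −78 °C → rt
Reagents that add atoms: iodine, II
Why: Directed ortho-metalation with a lithium amide should remove the proton flanked by both OMOM groups (most acidic, doubly coordinated) without touching the C–Br bond that an alkyllithium would exchange, and iodine traps the aryllithium.

Step 8
Reactants: 11 5-bromo-2-iodo-1,3-bis(methoxymethoxy)benzene; 4 (2R)-2-(propan-2-yl)oxirane
Product: 13 (2S)-1-[4-bromo-2,6-bis(methoxymethoxy)phenyl]-3-methylbutan-2-ol, via arylmagnesium chloride 12 (not isolated)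
Conditions: iPrMgCl·LiCl, THF, −20 °C; CuI (10 mol%), 4, −20 °C → rt; aq. NH4Cl
Reagents that add atoms: none
Why: Iodine–magnesium exchange is far faster at C–I than at C–Br, and the CuI-catalysed SN2 opening of the monosubstituted epoxide occurs at its CH2 group, so the stereocentre from L-valine is not touched and is named (S) in 13 only because CH2Ar ranks below isopropyl.

Step 9
Reactants: 13 (2S)-1-[4-bromo-2,6-bis(methoxymethoxy)phenyl]-3-methylbutan-2-ol
Product: 14 {[(2S)-1-[4-bromo-2,6-bis(methoxymethoxy)phenyl]-3-methylbutan-2-yl]oxy}(tert-butyl)dimethylsilane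
Conditions: TBSCl, imidazole, DMAP (cat.), DMF, 40 °C
Reagents that add atoms: tert-butyldimethylsilyl chloride, CC(C)(C)[Si](C)(C)Cl
Why: Imidazole-mediated silylation protects the secondary alcohol for the organometallic and basic steps without endangering the aryl MOM acetals.

Step 10
Reactants: 14 {[(2S)-1-[4-bromo-2,6-bis(methoxymethoxy)phenyl]-3-methylbutan-2-yl]oxy}(tert-butyl)dimethylsilane
Product: 15 {[(2S)-1-[4-bromo-3-iodo-2,6-bis(methoxymethoxy)phenyl]-3-methylbutan-2-yl]oxy}(tert-butyl)dimethylsilane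
Conditions: NIS, MeCN, 0 °C → rt, dark
Reagents that add atoms: N-iodosuccinimide, O=C1CCC(=O)N1I
Why: Electrophilic aromatic iodination under neutral conditions; the two remaining ring hydrogens are equivalent, each ortho to one OMOM and para to the other, so only one mono-iodide can form and it sits next to bromine.

Step 11
Reactants: 15 {[(2S)-1-[4-bromo-3-iodo-2,6-bis(methoxymethoxy)phenyl]-3-methylbutan-2-yl]oxy}(tert-butyl)dimethylsilane; 7 N-methoxy-N-methyl-2-[4-(prop-2-enyloxy)phenyl]acetamide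
Product: 17 1-{6-bromo-3-[(2S)-2-{[tert-butyl(dimethyl)silyl]oxy}-3-methylbutyl]-2,4-bis(methoxymethoxy)phenyl}-2-[4-(prop-2-enyloxy)phenyl]ethan-1-one, via ortho-bromoarylmagnesium chloride 16 (not isolated)
Conditions: iPrMgCl·LiCl, THF, −40 °C; 7, −40 → 0 °C; aq. NH4Cl
Reagents that add atoms: none
Why: Selective iodine–magnesium exchange gives an ortho-bromoaryl Grignard reagent that is stable below 0 °C, and its Weinreb ketone synthesis stops at the chelated tetrahedral adduct, which releases the ketone on work-up.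

Step 12
Reactants: 17 1-{6-bromo-3-[(2S)-2-{[tert-butyl(dimethyl)silyl]oxy}-3-methylbutyl]-2,4-bis(methoxymethoxy)phenyl}-2-[4-(prop-2-enyloxy)phenyl]ethan-1-one
Product: 18 1-{6-bromo-3-[(2S)-2-{[tert-butyl(dimethyl)silyl]oxy}-3-methylbutyl]-2,4-bis(methoxymethoxy)phenyl}-3-hydroxy-2-[4-(prop-2-enyloxy)phenyl]prop-2-en-1-one (enol form of the β-keto aldehyde)
Conditions: NaH, HCO2Et, EtOH (cat.), THF, 0 °C → rt; aq. NH4Cl
Reagents that add atoms: ethyl formate, CCOC=O
Why: Crossed Claisen condensation (α-formylation) of the benzylic ketone enolate with ethyl formate, driven by deprotonation of the β-keto aldehyde formed.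

Step 13
Reactants: 18 1-{6-bromo-3-[(2S)-2-{[tert-butyl(dimethyl)silyl]oxy}-3-methylbutyl]-2,4-bis(methoxymethoxy)phenyl}-3-hydroxy-2-[4-(prop-2-enyloxy)phenyl]prop-2-en-1-one
Product: 19 6-[(2S)-2-{[tert-butyl(dimethyl)silyl]oxy}-3-methylbutyl]-5,7-bis(methoxymethoxy)-3-[4-(prop-2-enyloxy)phenyl]-4H-chromen-4-one
Conditions: CuI (10 mol%), MeNHCH2CH2NHMe (20 mol%), Cs2CO3, toluene, 100 °C, argon
Reagents that add atoms: none
Why: Cs2CO3 turns the 2-aryl-3-hydroxypropenone into its delocalised enolate, which binds the diamine-ligated monovalent copper through the formyl-derived oxygen; activation of the neighbouring C8a–Br bond, helped by the ortho carbonyl, and C–O reductive elimination then form O1–C8a. The closest known reaction type is the copper-catalysed intramolecular Ullmann O-arylation of 1-(2-haloaryl)-1,3-dicarbonyl enolates to chromones and flavones. Ring C closes in a 6-exo-trig mode on the aryl carbon, the departing bromide lying outside the new ring. No stereocentre is formed and the remote (S) carbinol carbon is not involved. The step needs O- over C-arylation and attack by the formyl oxygen and not the ketone oxygen; both alternatives would require a four-membered ring, and the site of O1 is fixed by the bromine carried from 5-bromoresorcinol. Water and alcohols should be excluded so that the base does not deformylate the β-keto aldehyde before it cyclises.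

Step 14
Reactants: 19 6-[(2S)-2-{[tert-butyl(dimethyl)silyl]oxy}-3-methylbutyl]-5,7-bis(methoxymethoxy)-3-[4-(prop-2-enyloxy)phenyl]-4H-chromen-4-one
Product: 20 5,7-dihydroxy-6-[(2S)-2-hydroxy-3-methylbutyl]-3-[4-(prop-2-enyloxy)phenyl]-4H-chromen-4-one
Conditions: HCl (3 M in MeOH), THF, 45 °C
Reagents that add atoms: none
Why: Acid-catalysed acetal methanolysis removes both aryl MOM ethers and the same medium solvolyses the silyl ether, while the allyl ether, the chromone and the unactivated secondary alcohol are stable to dilute methanolic HCl.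

Step 15
Reactants: 20 5,7-dihydroxy-6-[(2S)-2-hydroxy-3-methylbutyl]-3-[4-(prop-2-enyloxy)phenyl]-4H-chromen-4-one; 21 3-chloro-3-methylbut-1-yne
Product: 22 5-hydroxy-6-[(2S)-2-hydroxy-3-methylbutyl]-7-[(2-methylbut-3-yn-2-yl)oxy]-3-[4-(prop-2-enyloxy)phenyl]-4H-chromen-4-one
Conditions: K2CO3, KI (cat.), CuI (cat.), acetone, reflux, argon
Reagents that add atoms: none
Why: Copper-assisted O-alkylation of a phenoxide with a tertiary propargylic chloride; 7-OH is the acidic vinylogous-acid phenol, whereas 5-OH is held in a hydrogen bond to the C4 carbonyl and the alcohol is not deprotonated by K2CO3.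

Step 16
Reactants: 22 5-hydroxy-6-[(2S)-2-hydroxy-3-methylbutyl]-7-[(2-methylbut-3-yn-2-yl)oxy]-3-[4-(prop-2-enyloxy)phenyl]-4H-chromen-4-one
Product: 23 6-[(2S)-2-hydroxy-3-methylbutyl]-5-methoxy-7-[(2-methylbut-3-yn-2-yl)oxy]-3-[4-(prop-2-enyloxy)phenyl]-4H-chromen-4-one
Conditions: MeI (excess), K2CO3, DMF, 40 °C
Reagents that add atoms: iodomethane, CI
Why: Williamson methylation under forcing conditions of the chelated 5-OH, now the only phenol; K2CO3 deprotonates neither the secondary alcohol nor the alkyne C–H.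

Step 17
Reactants: 23 6-[(2S)-2-hydroxy-3-methylbutyl]-5-methoxy-7-[(2-methylbut-3-yn-2-yl)oxy]-3-[4-(prop-2-enyloxy)phenyl]-4H-chromen-4-one
Product: 24 6-[(2S)-2-hydroxy-3-methylbutyl]-5-methoxy-7-[(2-methylbut-3-en-2-yl)oxy]-3-[4-(prop-2-enyloxy)phenyl]-4H-chromen-4-one
Conditions: H2 (1 atm), Lindlar catalyst (Pd on CaCO3, poisoned with Pb(OAc)2), quinoline, EtOAc, rt
Reagents that add atoms: none
Why: Lindlar semihydrogenation stops at the alkene and should spare the allyl ether and the chromone C2=C3 bond when hydrogen uptake is monitored.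

Step 18
Reactants: 24 6-[(2S)-2-hydroxy-3-methylbutyl]-5-methoxy-7-[(2-methylbut-3-en-2-yl)oxy]-3-[4-(prop-2-enyloxy)phenyl]-4H-chromen-4-one
Product: 26 7-hydroxy-6-[(2S)-2-hydroxy-3-methylbutyl]-5-methoxy-8-(3-methylbut-2-enyl)-3-[4-(prop-2-enyloxy)phenyl]-4H-chromen-4-one, via cyclohexadienone 25 (not isolated)
Conditions: PhNEt2, 130 °C, argon
Reagents that add atoms: none
Why: Aromatic Claisen rearrangement ([3,3]) of the 1,1-dimethylallyl aryl ether delivers the linear prenyl group to C8, the only free ortho position since C6 is substituted, and the dienone tautomerises to the phenol; the simple allyl ether on ring B needs a much higher temperature.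

Step 19
Reactants: 26 7-hydroxy-6-[(2S)-2-hydroxy-3-methylbutyl]-5-methoxy-8-(3-methylbut-2-enyl)-3-[4-(prop-2-enyloxy)phenyl]-4H-chromen-4-one
Product: 27 7-hydroxy-6-[(2S)-2-hydroxy-3-methylbutyl]-3-(4-hydroxyphenyl)-5-methoxy-8-(3-methylbut-2-enyl)-4H-chromen-4-one (CNP0323282.1)
Conditions: Pd(PPh3)4 (5 mol%), morpholine, THF, rt
Reagents that add atoms: none
Why: Tsuji–Trost deallylation: zerovalent palladium ionises the allyl aryl ether to a π-allyl complex that morpholine traps, while the trisubstituted prenyl alkene, the phenols and the alcohol are inert.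

**Compound list**

1 | L-valine | CC(C)[C@H](N)C(=O)O | starting material
2 | (2S)-2-chloro-3-methylbutanoic acid | CC(C)[C@H](Cl)C(=O)O | intermediate
3 | (2S)-2-chloro-3-methylbutan-1-ol | CC(C)[C@H](Cl)CO | intermediate
4 | (2R)-2-(propan-2-yl)oxirane | CC(C)[C@@H]1CO1 | intermediate
5 | 4-hydroxyphenylacetic acid | OC(=O)Cc1ccc(O)cc1 | starting material
6 | 2-(4-hydroxyphenyl)-N-methoxy-N-methylacetamide | CON(C)C(=O)Cc1ccc(O)cc1 | intermediate
7 | N-methoxy-N-methyl-2-[4-(prop-2-enyloxy)phenyl]acetamide | CON(C)C(=O)Cc1ccc(OCC=C)cc1 | intermediate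
8 | 5-bromoresorcinol | Oc1cc(O)cc(Br)c1 | starting material
9 | 1-bromo-3,5-bis(methoxymethoxy)benzene | COCOc1cc(Br)cc(OCOC)c1 | intermediate
10 | [4-bromo-2,6-bis(methoxymethoxy)phenyl]lithium (formed in the flask) | [Li]c1c(OCOC)cc(Br)cc1OCOC | intermediate
11 | 5-bromo-2-iodo-1,3-bis(methoxymethoxy)benzene | COCOc1cc(Br)cc(OCOC)c1I | intermediate
12 | [4-bromo-2,6-bis(methoxymethoxy)phenyl]magnesium chloride (formed in the flask) | Cl[Mg]c1c(OCOC)cc(Br)cc1OCOC | intermediate
13 | (2S)-1-[4-bromo-2,6-bis(methoxymethoxy)phenyl]-3-methylbutan-2-ol | COCOc1cc(Br)cc(OCOC)c1C[C@H](O)C(C)C | intermediate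
14 | {[(2S)-1-[4-bromo-2,6-bis(methoxymethoxy)phenyl]-3-methylbutan-2-yl]oxy}(tert-butyl)dimethylsilane | COCOc1cc(Br)cc(OCOC)c1C[C@H](O[Si](C)(C)C(C)(C)C)C(C)C | intermediate
15 | {[(2S)-1-[4-bromo-3-iodo-2,6-bis(methoxymethoxy)phenyl]-3-methylbutan-2-yl]oxy}(tert-butyl)dimethylsilane | COCOc1cc(Br)c(I)c(OCOC)c1C[C@H](O[Si](C)(C)C(C)(C)C)C(C)C | intermediate
16 | {6-bromo-3-[(2S)-2-{[tert-butyl(dimethyl)silyl]oxy}-3-methylbutyl]-2,4-bis(methoxymethoxy)phenyl}magnesium chloride (formed in the flask) | COCOc1cc(Br)c([Mg]Cl)c(OCOC)c1C[C@H](O[Si](C)(C)C(C)(C)C)C(C)C | intermediate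
17 | 1-{6-bromo-3-[(2S)-2-{[tert-butyl(dimethyl)silyl]oxy}-3-methylbutyl]-2,4-bis(methoxymethoxy)phenyl}-2-[4-(prop-2-enyloxy)phenyl]ethan-1-one | COCOc1cc(Br)c(C(=O)Cc2ccc(OCC=C)cc2)c(OCOC)c1C[C@H](O[Si](C)(C)C(C)(C)C)C(C)C | intermediate
18 | 1-{6-bromo-3-[(2S)-2-{[tert-butyl(dimethyl)silyl]oxy}-3-methylbutyl]-2,4-bis(methoxymethoxy)phenyl}-3-hydroxy-2-[4-(prop-2-enyloxy)phenyl]prop-2-en-1-one | COCOc1c(C[C@H](O[Si](C)(C)C(C)(C)C)C(C)C)c(OCOC)cc(Br)c1C(=O)C(=CO)c1ccc(OCC=C)cc1 | intermediate
19 | 6-[(2S)-2-{[tert-butyl(dimethyl)silyl]oxy}-3-methylbutyl]-5,7-bis(methoxymethoxy)-3-[4-(prop-2-enyloxy)phenyl]-4H-chromen-4-one | COCOc1c(C[C@H](O[Si](C)(C)C(C)(C)C)C(C)C)c(OCOC)cc2occ(-c3ccc(OCC=C)cc3)c(=O)c12 | intermediate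
20 | 5,7-dihydroxy-6-[(2S)-2-hydroxy-3-methylbutyl]-3-[4-(prop-2-enyloxy)phenyl]-4H-chromen-4-one | Oc1c(C[C@H](O)C(C)C)c(O)cc2occ(-c3ccc(OCC=C)cc3)c(=O)c12 | intermediate
21 | 3-chloro-3-methylbut-1-yne | CC(C)(Cl)C#C | starting material
22 | 5-hydroxy-6-[(2S)-2-hydroxy-3-methylbutyl]-7-[(2-methylbut-3-yn-2-yl)oxy]-3-[4-(prop-2-enyloxy)phenyl]-4H-chromen-4-one | Oc1c(C[C@H](O)C(C)C)c(OC(C)(C)C#C)cc2occ(-c3ccc(OCC=C)cc3)c(=O)c12 | intermediate
23 | 6-[(2S)-2-hydroxy-3-methylbutyl]-5-methoxy-7-[(2-methylbut-3-yn-2-yl)oxy]-3-[4-(prop-2-enyloxy)phenyl]-4H-chromen-4-one | COc1c(C[C@H](O)C(C)C)c(OC(C)(C)C#C)cc2occ(-c3ccc(OCC=C)cc3)c(=O)c12 | intermediate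
24 | 6-[(2S)-2-hydroxy-3-methylbutyl]-5-methoxy-7-[(2-methylbut-3-en-2-yl)oxy]-3-[4-(prop-2-enyloxy)phenyl]-4H-chromen-4-one | COc1c(C[C@H](O)C(C)C)c(OC(C)(C)C=C)cc2occ(-c3ccc(OCC=C)cc3)c(=O)c12 | intermediate
25 | 6-[(2S)-2-hydroxy-3-methylbutyl]-5-methoxy-8-(3-methylbut-2-enyl)-3-[4-(prop-2-enyloxy)phenyl]-8H-chromene-4,7-dione (both C8 epimers, formed in the flask) | COC1=C(C[C@H](O)C(C)C)C(=O)C(CC=C(C)C)C2=C1C(=O)C(c1ccc(OCC=C)cc1)=CO2 | intermediate
26 | 7-hydroxy-6-[(2S)-2-hydroxy-3-methylbutyl]-5-methoxy-8-(3-methylbut-2-enyl)-3-[4-(prop-2-enyloxy)phenyl]-4H-chromen-4-one | COc1c(C[C@H](O)C(C)C)c(O)c(CC=C(C)C)c2occ(-c3ccc(OCC=C)cc3)c(=O)c12 | intermediate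
27 | 7-hydroxy-6-[(2S)-2-hydroxy-3-methylbutyl]-3-(4-hydroxyphenyl)-5-methoxy-8-(3-methylbut-2-enyl)-4H-chromen-4-one | COc1c(C[C@H](O)C(C)C)c(O)c(CC=C(C)C)c2occ(-c3ccc(O)cc3)c(=O)c12 | target

**Totals**

Total step count: 19.
Longest linear sequence: 15 steps (L-valine, steps 1–3, then steps 8–19).

**Steps most likely to fail, with fallbacks**

Step 13. The base may strip the formyl group by retro-Claisen cleavage faster than copper closes the ring, or the C–Br bond may be reduced, because the carbonyl is twisted between two ortho substituents. The fallback puts the oxygen on C8a before the one-carbon unit. It sets out from ketone 17: copper-catalysed hydroxylation of the aryl bromide (Cu(acac)2, N,N'-bis(4-hydroxy-2,6-dimethylphenyl)oxalamide, LiOH, DMSO/H2O, 80 °C) should give 1-{3-[(2S)-2-{[tert-butyl(dimethyl)silyl]oxy}-3-methylbutyl]-6-hydroxy-2,4-bis(methoxymethoxy)phenyl}-2-[4-(prop-2-enyloxy)phenyl]ethan-1-one F1. Heating F1 with N,N-dimethylformamide dimethyl acetal in toluene should give the enaminone 1-{3-[(2S)-2-{[tert-butyl(dimethyl)silyl]oxy}-3-methylbutyl]-6-hydroxy-2,4-bis(methoxymethoxy)phenyl}-3-(dimethylamino)-2-[4-(prop-2-enyloxy)phenyl]prop-2-en-1-one F2, which closes by conjugate addition of the phenol and loss of dimethylamine (the classical deoxybenzoin route to isoflavones). The fallback comes back to the route at 19.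

Step 11. The doubly ortho-substituted Grignard reagent may deprotonate the acidic benzylic position of the Weinreb amide instead of adding to it, returning the reduced arene. The fallback builds the ketone from an aldehyde and a benzyl nucleophile. It sets out from iodide 15: the Grignard reagent 16 is quenched with DMF to give 6-bromo-3-[(2S)-2-{[tert-butyl(dimethyl)silyl]oxy}-3-methylbutyl]-2,4-bis(methoxymethoxy)benzaldehyde F3. Commercial [4-(prop-2-enyloxy)phenyl]methanol is converted with SOCl2 into 1-(chloromethyl)-4-(prop-2-enyloxy)benzene F4 and then with Mg turnings in THF into [4-(prop-2-enyloxy)benzyl]magnesium chloride F5. Addition of F5 to F3 should give 1-{6-bromo-3-[(2S)-2-{[tert-butyl(dimethyl)silyl]oxy}-3-methylbutyl]-2,4-bis(methoxymethoxy)phenyl}-2-[4-(prop-2-enyloxy)phenyl]ethan-1-ol F6 (both carbinol epimers), and Dess–Martin oxidation returns to the route at 17.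

Step 15. O-alkylation of the weakly nucleophilic 7-phenoxide, flanked by the C6 chain, with a tertiary propargylic chloride may be too slow, so that elimination of the chloride or alkyne coupling takes over. The fallback brings the five-carbon unit in as a primary halide and moves it to carbon by a 1,3-shift. It sets out from 20: prenyl bromide and K2CO3 in acetone should give 5-hydroxy-6-[(2S)-2-hydroxy-3-methylbutyl]-7-[(3-methylbut-2-enyl)oxy]-3-[4-(prop-2-enyloxy)phenyl]-4H-chromen-4-one F7. Methylation with MeI and K2CO3 in DMF gives 6-[(2S)-2-hydroxy-3-methylbutyl]-5-methoxy-7-[(3-methylbut-2-enyl)oxy]-3-[4-(prop-2-enyloxy)phenyl]-4H-chromen-4-one F8. The acidic aluminosilicate clay montmorillonite K10 (approximate formula Al2Si4O10(OH)2·nH2O) in CH2Cl2 at 0 °C then promotes the known ion-pair 1,3-shift of the prenyl group to the only free ortho position, C8, coming back to the route at 26.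

**Further compounds**

F1 | step 13 | 1-{3-[(2S)-2-{[tert-butyl(dimethyl)silyl]oxy}-3-methylbutyl]-6-hydroxy-2,4-bis(methoxymethoxy)phenyl}-2-[4-(prop-2-enyloxy)phenyl]ethan-1-one | COCOc1cc(O)c(C(=O)Cc2ccc(OCC=C)cc2)c(OCOC)c1C[C@H](O[Si](C)(C)C(C)(C)C)C(C)C
F2 | step 13 | 1-{3-[(2S)-2-{[tert-butyl(dimethyl)silyl]oxy}-3-methylbutyl]-6-hydroxy-2,4-bis(methoxymethoxy)phenyl}-3-(dimethylamino)-2-[4-(prop-2-enyloxy)phenyl]prop-2-en-1-one | COCOc1cc(O)c(C(=O)C(=CN(C)C)c2ccc(OCC=C)cc2)c(OCOC)c1C[C@H](O[Si](C)(C)C(C)(C)C)C(C)C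
F3 | step 11 | 6-bromo-3-[(2S)-2-{[tert-butyl(dimethyl)silyl]oxy}-3-methylbutyl]-2,4-bis(methoxymethoxy)benzaldehyde | COCOc1cc(Br)c(C=O)c(OCOC)c1C[C@H](O[Si](C)(C)C(C)(C)C)C(C)C
F4 | step 11 | 1-(chloromethyl)-4-(prop-2-enyloxy)benzene | ClCc1ccc(OCC=C)cc1
F5 | step 11 | [4-(prop-2-enyloxy)benzyl]magnesium chloride | Cl[Mg]Cc1ccc(OCC=C)cc1
F6 | step 11 | 1-{6-bromo-3-[(2S)-2-{[tert-butyl(dimethyl)silyl]oxy}-3-methylbutyl]-2,4-bis(methoxymethoxy)phenyl}-2-[4-(prop-2-enyloxy)phenyl]ethan-1-ol | COCOc1cc(Br)c(C(O)Cc2ccc(OCC=C)cc2)c(OCOC)c1C[C@H](O[Si](C)(C)C(C)(C)C)C(C)C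
F7 | step 15 | 5-hydroxy-6-[(2S)-2-hydroxy-3-methylbutyl]-7-[(3-methylbut-2-enyl)oxy]-3-[4-(prop-2-enyloxy)phenyl]-4H-chromen-4-one | Oc1c(C[C@H](O)C(C)C)c(OCC=C(C)C)cc2occ(-c3ccc(OCC=C)cc3)c(=O)c12
F8 | step 15 | 6-[(2S)-2-hydroxy-3-methylbutyl]-5-methoxy-7-[(3-methylbut-2-enyl)oxy]-3-[4-(prop-2-enyloxy)phenyl]-4H-chromen-4-one | COc1c(C[C@H](O)C(C)C)c(OCC=C(C)C)cc2occ(-c3ccc(OCC=C)cc3)c(=O)c12
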